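A direct plan would take the pyranone ring from a purchased chromone (as its bis-MOM ether A1) and set both dioxane centres by an auxiliary-controlled syn glycolate aldol (imide A2). It would then remove the auxiliary, mask the primary alcohol as a trityl ether (A3), close the dioxane by copper-catalysed intramolecular O-arylation (bromide A4), convert the bromide into boronic acid A5, join the halves by Rh-catalysed asymmetric 1,4-addition (A6) and finish with one acidic global deprotection.
Its weakest steps would be: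
- The copper-catalysed O-arylation that closes the dioxane from A3: a secondary benzylic alkoxide with a β-aryloxy group is heated with carbonate at 110 °C, where retro-aldol fragmentation, β-elimination and loss of I/Br selectivity compete. It also forces the trityl group, which builds nothing.
- The Rh-catalysed 1,4-addition of A5 to A1: 5-alkoxychromones are sluggish acceptors, the electron-rich boronic acid protodeboronates, the sense of induction is only assumed, and the most advanced fragment is spent in the least secure step.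
- The final acid treatment of A6: three MOM groups and a trityl group leave at once, setting free formaldehyde and trityl cation next to a phloroglucinol ring and an acid-ionisable benzylic aryl ether.

**Retrosynthetic overview**
1. Silandrin ⇐ neutral hydrogenolysis of the three aryl benzyl ethers of 18.
2. Pyranone ring (closed last) ⇐ Knoevenagel union of dioxane aldehyde 13 with phloroglucinol β-keto ester 15 (C2–C3), then catalyst-controlled 6-endo oxa-Michael closure (O1–C2) and decarboxylation. The flavanone centre is set in the ring closure, not by a metal-catalysed aryl transfer.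
3. Dioxane C2–aryl bond ⇐ C-arylation of the cyclic oxocarbenium ion from lactol acetate 7 with guaiacyl trifluoroborate 9. The feature used: C2 of the dioxane ring carries the ring oxygen O1 and the electron-rich, para-oxygenated guaiacyl ring, so it is an acetal carbon in disguise; the neighbouring C3 directs the aryl group trans.
4. Dioxane ring (closed first) ⇐ Mitsunobu ether from phenol 1 and (S)-glycerate 2 (C3 from the chiral pool; the O4–C3 regiochemistry is fixed by the one free phenol), then lactonisation (O1–C2).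
5. No auxiliary, no trityl group, no copper ring closure; the only ionising step comes before the flavanone exists, and the last step is neutral.

Key step: step 5

**Assumptions**
- The target is read as the (2S)-flavanone with a trans-(2R,3R)-benzodioxane whose aryl-bearing C2 sits on the oxygen para to the flavanone.
- Whichever pseudoenantiomer of the thiourea gives the 2S flavanone is used in step 10.
- Compounds 1, 2, 8 and 14 are taken as catalogue compounds.
- The route is a design from known reaction classes and has not been run.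

**Route**

Step 1
Reactants: 1 methyl 4-(benzyloxy)-3-hydroxybenzoate; 2 methyl (2S)-3-(benzyloxy)-2-hydroxypropanoate
Product: 3 methyl 4-(benzyloxy)-3-{[(2R)-3-(benzyloxy)-1-methoxy-1-oxopropan-2-yl]oxy}benzoate
Conditions: PPh3, DIAD, THF, 0 °C → rt
Reagents that add atoms: none
Why: Mitsunobu etherification; the only free phenol of 1 (meta to the ester) displaces the activated secondary alcohol of 2 with SN2 inversion (S → R), which sets dioxane C3 from the chiral pool and fixes the regiochemistry of the future ring.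

Step 2
Reactants: 3 methyl 4-(benzyloxy)-3-{[(2R)-3-(benzyloxy)-1-methoxy-1-oxopropan-2-yl]oxy}benzoate
Product: 5 methyl (3R)-3-(hydroxymethyl)-2-oxo-2,3-dihydro-1,4-benzodioxine-6-carboxylate, via methyl 4-hydroxy-3-{[(2R)-3-hydroxy-1-methoxy-1-oxopropan-2-yl]oxy}benzoate 4 (not isolated)
Conditions: H2 (1 atm), 10% Pd/C, EtOAc/MeOH, rt; filter, concentrate; TsOH·H2O (cat.), toluene (dilute), 4 Å MS, 90 °C
Reagents that add atoms: none
Why: Hydrogenolysis frees the phenol para to the benzoate and the primary alcohol; acid-catalysed transesterification then closes the six-membered aryl lactone (6-exo-trig), and the stereocentre is not touched under acid.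

Step 3
Reactants: 5 methyl (3R)-3-(hydroxymethyl)-2-oxo-2,3-dihydro-1,4-benzodioxine-6-carboxylate
Product: 7 methyl (3R)-2-(acetyloxy)-3-[(acetyloxy)methyl]-2,3-dihydro-1,4-benzodioxine-6-carboxylate (both C2 anomers), via the aluminium alkoxide of lactol methyl (3R)-2-hydroxy-3-(hydroxymethyl)-2,3-dihydro-1,4-benzodioxine-6-carboxylate 6 (not isolated)
Conditions: DIBAL-H (2.3 equiv), CH2Cl2, −78 °C; then pyridine, DMAP, Ac2O, −78 → 0 °C
Reagents that add atoms: acetic anhydride, CC(=O)OC(C)=O
Why: Reductive acetylation of a lactone (Rychnovsky type); at −78 °C DIBAL-H should reduce the activated aryl-ester lactone much faster than the methyl benzoate, and the aluminium hemiacetal is trapped in situ as the anomeric acetate, the primary alkoxide being acetylated as well.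

Step 4
Reactants: 8 [4-(benzyloxy)-3-methoxyphenyl]boronic acid
Product: 9 potassium [4-(benzyloxy)-3-methoxyphenyl]trifluoroborate
Conditions: KHF2 (aq.), MeOH, rt
Reagents that add atoms: potassium hydrogen difluoride, [K+].[F-].F
Why: Standard conversion of a boronic acid into its bench-stable trifluoroborate salt.

Step 5
Reactants: 7 methyl (3R)-2-(acetyloxy)-3-[(acetyloxy)methyl]-2,3-dihydro-1,4-benzodioxine-6-carboxylate; 9 potassium [4-(benzyloxy)-3-methoxyphenyl]trifluoroborate
Product: 11 methyl (2R,3R)-3-[(acetyloxy)methyl]-2-[4-(benzyloxy)-3-methoxyphenyl]-2,3-dihydro-1,4-benzodioxine-6-carboxylate, via the cyclic oxocarbenium ion (3R)-3-[(acetyloxy)methyl]-6-(methoxycarbonyl)-3H-1,4-benzodioxin-1-ium 10 (not isolated)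
Conditions: 9 (1.5 equiv), BF3·OEt2 (3 equiv), CH2Cl2/MeCN, −40 → 0 °C
Reagents that add atoms: none
Why: BF3 abstracts fluoride from 9 to give the aryldifluoroborane, the anomeric acetate of 7 ionises to the oxocarbenium ion 10 (C2=O1+), and the aryl group is transferred from boron to C2 by ipso substitution, so the new C–C bond is regiospecifically para to the benzyloxy group. The closest known reaction type is the Lewis-acid-promoted coupling of potassium organotrifluoroborates with O,O-acetals and lactol acetates, a C-aryl-glycoside-type alkylation. No ring is closed: the dioxane ring is already in place and only the C2 substituent is exchanged from acetate to the guaiacyl ring. The new stereocentre C2 is controlled by C3: the aryl group should enter anti to the CH2OAc group (steric shielding and possible acyloxonium participation both block the syn face), giving the 2,3-trans (2R,3R) isomer, which is also the thermodynamic one. The step needs a single arylation at C2 without loss of the C3 proton (benzodioxine formation) and without a second ionisation of the product at C2–O1. Low temperature, a limited excess of 9, and the fact that acetate leaves far more easily than the ring aryloxy group (which would in any case reclose intramolecularly) should secure this.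

Step 6
Reactants: 11 methyl (2R,3R)-3-[(acetyloxy)methyl]-2-[4-(benzyloxy)-3-methoxyphenyl]-2,3-dihydro-1,4-benzodioxine-6-carboxylate
Product: 12 [(2R,3R)-2-[4-(benzyloxy)-3-methoxyphenyl]-2,3-dihydro-1,4-benzodioxine-3,6-diyl]dimethanol
Conditions: LiAlH4, THF, 0 °C
Reagents that add atoms: none
Why: Hydride reduction of the benzoate to the benzylic alcohol and reductive cleavage of the acetate in one operation; the ethers and both stereocentres are inert.

Step 7
Reactants: 12 [(2R,3R)-2-[4-(benzyloxy)-3-methoxyphenyl]-2,3-dihydro-1,4-benzodioxine-3,6-diyl]dimethanol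
Product: 13 (2R,3R)-2-[4-(benzyloxy)-3-methoxyphenyl]-3-(hydroxymethyl)-2,3-dihydro-1,4-benzodioxine-6-carbaldehyde
Conditions: activated MnO2 (excess), CH2Cl2, rt
Reagents that add atoms: none
Why: Chemoselective MnO2 oxidation of the benzylic primary alcohol only, so the aliphatic CH2OH needs no protecting group.

Step 8
Reactants: 14 1-[2,4-bis(benzyloxy)-6-hydroxyphenyl]ethan-1-one
Product: 15 tert-butyl 3-[2,4-bis(benzyloxy)-6-hydroxyphenyl]-3-oxopropanoate
Conditions: LiHMDS (3.2 equiv), THF, −78 °C; Boc2O (1.1 equiv), −78 → 0 °C; aq. NH4Cl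
Reagents that add atoms: di-tert-butyl dicarbonate, CC(C)(C)OC(=O)OC(=O)OC(C)(C)C
Why: Claisen-type C-acylation of the phenoxide/enolate dianion of an o-hydroxyacetophenone (an O-Boc intermediate would converge by Baker–Venkataraman-type O→C transfer); the tert-butyl ester blocks 4-hydroxycoumarin formation and allows acidic decarboxylation later.

Step 9
Reactants: 13 (2R,3R)-2-[4-(benzyloxy)-3-methoxyphenyl]-3-(hydroxymethyl)-2,3-dihydro-1,4-benzodioxine-6-carbaldehyde; 15 tert-butyl 3-[2,4-bis(benzyloxy)-6-hydroxyphenyl]-3-oxopropanoate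
Product: 16 tert-butyl 2-[2,4-bis(benzyloxy)-6-hydroxybenzoyl]-3-{(2R,3R)-2-[4-(benzyloxy)-3-methoxyphenyl]-3-(hydroxymethyl)-2,3-dihydro-1,4-benzodioxin-6-yl}prop-2-enoate (E/Z mixture)
Conditions: piperidine (cat.), AcOH (cat.), toluene, 4 Å MS, rt → 40 °C
Reagents that add atoms: none
Why: Knoevenagel condensation under buffered piperidinium acetate joins the two halves through the C2–C3 bond; both alkene isomers converge in step 10.

Step 10
Reactants: 16 tert-butyl 2-[2,4-bis(benzyloxy)-6-hydroxybenzoyl]-3-{(2R,3R)-2-[4-(benzyloxy)-3-methoxyphenyl]-3-(hydroxymethyl)-2,3-dihydro-1,4-benzodioxin-6-yl}prop-2-enoate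
Product: 18 (2S)-5,7-bis(benzyloxy)-2-{(2R,3R)-2-[4-(benzyloxy)-3-methoxyphenyl]-3-(hydroxymethyl)-2,3-dihydro-1,4-benzodioxin-6-yl}-2,3-dihydro-4H-chromen-4-one, via tert-butyl (2S)-5,7-bis(benzyloxy)-2-{(2R,3R)-2-[4-(benzyloxy)-3-methoxyphenyl]-3-(hydroxymethyl)-2,3-dihydro-1,4-benzodioxin-6-yl}-4-oxo-3,4-dihydro-2H-chromene-3-carboxylate 17 (not isolated)
Conditions: 9-amino-9-deoxy-epi-quinidine or -epi-quinine 3,5-bis(trifluoromethyl)phenylthiourea (10 mol %, the pseudoenantiomer that furnishes (2S)-18), toluene, −25 °C; then TsOH·H2O, 80 °C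
Reagents that add atoms: none
Why: Bifunctional cinchona–thiourea-catalysed intramolecular oxa-Michael addition (6-endo-trig) of the phenol to the doubly activated alkylidene sets flavanone C2 (S) under catalyst control, independent of the remote dioxane centres; acid then cleaves the tert-butyl ester and the β-keto acid decarboxylates, which makes the closure irreversible.

Step 11
Reactants: 18 (2S)-5,7-bis(benzyloxy)-2-{(2R,3R)-2-[4-(benzyloxy)-3-methoxyphenyl]-3-(hydroxymethyl)-2,3-dihydro-1,4-benzodioxin-6-yl}-2,3-dihydro-4H-chromen-4-one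
Product: 19 silandrin, (2S)-5,7-dihydroxy-2-[(2R,3R)-2-(4-hydroxy-3-methoxyphenyl)-3-(hydroxymethyl)-2,3-dihydro-1,4-benzodioxin-6-yl]-2,3-dihydro-4H-chromen-4-one
Conditions: H2 (1 atm), 10% Pd/C, EtOAc/MeOH, rt, stopped at completion
Reagents that add atoms: none
Why: Neutral hydrogenolysis of three aryl benzyl ethers; no acid or base reaches the base-labile flavanone C2 or the acid-ionisable dioxane C2–O1 bond.

**Compound list**
1 | methyl 4-(benzyloxy)-3-hydroxybenzoate | COC(=O)c1ccc(OCc2ccccc2)c(O)c1 | starting material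
2 | methyl (2S)-3-(benzyloxy)-2-hydroxypropanoate | COC(=O)[C@@H](O)COCc1ccccc1 | starting material
3 | methyl 4-(benzyloxy)-3-{[(2R)-3-(benzyloxy)-1-methoxy-1-oxopropan-2-yl]oxy}benzoate | COC(=O)c1ccc(OCc2ccccc2)c(O[C@H](COCc2ccccc2)C(=O)OC)c1 | intermediate
4 | methyl 4-hydroxy-3-{[(2R)-3-hydroxy-1-methoxy-1-oxopropan-2-yl]oxy}benzoate | COC(=O)c1ccc(O)c(O[C@H](CO)C(=O)OC)c1 | intermediate (not isolated)
5 | methyl (3R)-3-(hydroxymethyl)-2-oxo-2,3-dihydro-1,4-benzodioxine-6-carboxylate | COC(=O)c1ccc2c(c1)O[C@H](CO)C(=O)O2 | intermediate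
6 | methyl (3R)-2-hydroxy-3-(hydroxymethyl)-2,3-dihydro-1,4-benzodioxine-6-carboxylate (lactol; present in step 3 as its aluminium alkoxide) | COC(=O)c1ccc2c(c1)O[C@H](CO)C(O)O2 | intermediate (not isolated)
7 | methyl (3R)-2-(acetyloxy)-3-[(acetyloxy)methyl]-2,3-dihydro-1,4-benzodioxine-6-carboxylate | COC(=O)c1ccc2c(c1)O[C@H](COC(C)=O)C(OC(C)=O)O2 | intermediate
8 | [4-(benzyloxy)-3-methoxyphenyl]boronic acid | COc1cc(B(O)O)ccc1OCc1ccccc1 | starting material
9 | potassium [4-(benzyloxy)-3-methoxyphenyl]trifluoroborate | COc1cc([B-](F)(F)F)ccc1OCc1ccccc1.[K+] | intermediate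
10 | (3R)-3-[(acetyloxy)methyl]-6-(methoxycarbonyl)-3H-1,4-benzodioxin-1-ium (cyclic oxocarbenium ion) | COC(=O)c1ccc2c(c1)O[C@H](COC(C)=O)C=[O+]2 | intermediate (not isolated)
11 | methyl (2R,3R)-3-[(acetyloxy)methyl]-2-[4-(benzyloxy)-3-methoxyphenyl]-2,3-dihydro-1,4-benzodioxine-6-carboxylate | COC(=O)c1ccc2c(c1)O[C@H](COC(C)=O)[C@@H](c1ccc(OCc3ccccc3)c(OC)c1)O2 | intermediate
12 | [(2R,3R)-2-[4-(benzyloxy)-3-methoxyphenyl]-2,3-dihydro-1,4-benzodioxine-3,6-diyl]dimethanol | OCc1ccc2c(c1)O[C@H](CO)[C@@H](c1ccc(OCc3ccccc3)c(OC)c1)O2 | intermediate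
13 | (2R,3R)-2-[4-(benzyloxy)-3-methoxyphenyl]-3-(hydroxymethyl)-2,3-dihydro-1,4-benzodioxine-6-carbaldehyde | O=Cc1ccc2c(c1)O[C@H](CO)[C@@H](c1ccc(OCc3ccccc3)c(OC)c1)O2 | intermediate
14 | 1-[2,4-bis(benzyloxy)-6-hydroxyphenyl]ethan-1-one | CC(=O)c1c(O)cc(OCc2ccccc2)cc1OCc1ccccc1 | starting material
15 | tert-butyl 3-[2,4-bis(benzyloxy)-6-hydroxyphenyl]-3-oxopropanoate | CC(C)(C)OC(=O)CC(=O)c1c(O)cc(OCc2ccccc2)cc1OCc1ccccc1 | intermediate
16 | tert-butyl 2-[2,4-bis(benzyloxy)-6-hydroxybenzoyl]-3-{(2R,3R)-2-[4-(benzyloxy)-3-methoxyphenyl]-3-(hydroxymethyl)-2,3-dihydro-1,4-benzodioxin-6-yl}prop-2-enoate (E/Z mixture) | CC(C)(C)OC(=O)C(=Cc1ccc2c(c1)O[C@H](CO)[C@@H](c1ccc(OCc3ccccc3)c(OC)c1)O2)C(=O)c1c(O)cc(OCc2ccccc2)cc1OCc1ccccc1 | intermediate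
17 | tert-butyl (2S)-5,7-bis(benzyloxy)-2-{(2R,3R)-2-[4-(benzyloxy)-3-methoxyphenyl]-3-(hydroxymethyl)-2,3-dihydro-1,4-benzodioxin-6-yl}-4-oxo-3,4-dihydro-2H-chromene-3-carboxylate | CC(C)(C)OC(=O)C1C(=O)c2c(OCc3ccccc3)cc(OCc3ccccc3)cc2O[C@@H]1c1ccc2c(c1)O[C@H](CO)[C@@H](c1ccc(OCc3ccccc3)c(OC)c1)O2 | intermediate (not isolated)
18 | (2S)-5,7-bis(benzyloxy)-2-{(2R,3R)-2-[4-(benzyloxy)-3-methoxyphenyl]-3-(hydroxymethyl)-2,3-dihydro-1,4-benzodioxin-6-yl}-2,3-dihydro-4H-chromen-4-one | O=C1C[C@@H](c2ccc3c(c2)O[C@H](CO)[C@@H](c2ccc(OCc4ccccc4)c(OC)c2)O3)Oc2cc(OCc3ccccc3)cc(OCc3ccccc3)c12 | intermediate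
19 | silandrin, (2S)-5,7-dihydroxy-2-[(2R,3R)-2-(4-hydroxy-3-methoxyphenyl)-3-(hydroxymethyl)-2,3-dihydro-1,4-benzodioxin-6-yl]-2,3-dihydro-4H-chromen-4-one | COc1cc([C@H]2Oc3ccc([C@@H]4CC(=O)c5c(O)cc(O)cc5O4)cc3O[C@@H]2CO)ccc1O | target

**Step count**
Total: 11 steps. Longest linear sequence: 9 steps (1, 2, 3, 5, 6, 7, 9, 10, 11); steps 4 and 8 are one-step side branches.

**Steps most likely to fail**

Step 5 (C-arylation). The anomeric acetate may ionise slowly because the ring oxygen is conjugated to the para ester; the cation may lose the C3 proton to give the benzodioxine; or the product may re-ionise at C2–O1 and take up a second aryl group. The fallback sets out from lactone 5 and comes back at diol 12. Lactone 5 would be opened with N,O-dimethylhydroxylamine hydrochloride and i-PrMgCl (THF, −20 °C) to the Weinreb amide methyl 4-hydroxy-3-{[(2R)-3-hydroxy-1-[methoxy(methyl)amino]-1-oxopropan-2-yl]oxy}benzoate F1. [4-(Benzyloxy)-3-methoxyphenyl]magnesium bromide F2 (from 1-(benzyloxy)-4-bromo-2-methoxybenzene and Mg; excess, −78 °C) would give the aryl ketone methyl 3-{[(2R)-1-[4-(benzyloxy)-3-methoxyphenyl]-3-hydroxy-1-oxopropan-2-yl]oxy}-4-hydroxybenzoate F3. Cold NaBH4 would give the benzylic alcohols methyl 3-{[(2R)-1-[4-(benzyloxy)-3-methoxyphenyl]-1,3-dihydroxypropan-2-yl]oxy}-4-hydroxybenzoate F4 as an epimer mixture. Catalytic TsOH in toluene would then close the ring through the p-benzyloxybenzyl cation, both epimers converging on the trans ester methyl (2R,3R)-2-[4-(benzyloxy)-3-methoxyphenyl]-3-(hydroxymethyl)-2,3-dihydro-1,4-benzodioxine-6-carboxylate F5, which LiAlH4 reduces to 12.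

Step 10 (asymmetric oxa-Michael closure). Facial control by the catalyst may be weak on the di-ortho-substituted aroyl acceptor, or retro-oxa-Michael equilibration before decarboxylation may deliver both C2 epimers. The fallback sets out from aldehyde 13 and acetophenone 14 and comes back at 18. Claisen–Schmidt condensation (KOH, EtOH) would give the chalcone (E)-1-[2,4-bis(benzyloxy)-6-hydroxyphenyl]-3-{(2R,3R)-2-[4-(benzyloxy)-3-methoxyphenyl]-3-(hydroxymethyl)-2,3-dihydro-1,4-benzodioxin-6-yl}prop-2-en-1-one F6. NaOAc in hot EtOH would cyclise it without control to 18 together with its (2R) epimer F7. Noyori–Ikariya transfer hydrogenation (Ru- or Rh-TsDPEN, HCO2H/Et3N), with the catalyst enantiomer matched to the 2R series, would then reduce F7 to the cis-(2R,4R)-flavan-4-ol F8 and leave 18, which is separated by chromatography.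

Step 2 (lactonisation). Intermolecular transesterification through the free primary alcohol may compete with ring closure, or the aryl lactone may reopen on isolation. The fallback sets out from diester 3 and comes back at diacetate 7, so the lactone is never made. DIBAL-H (1 equiv, toluene, −78 °C) would reduce the more electrophilic α-aryloxy ester to the aldehyde methyl 4-(benzyloxy)-3-{[(2R)-3-(benzyloxy)-1-oxopropan-2-yl]oxy}benzoate F9. Hydrogenolysis (H2, Pd/C, EtOAc) would free the phenol, which closes onto the aldehyde to give lactol 6 as the free hemiacetal, and Ac2O/pyridine would give 7.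

**Further compounds**
F1 | step 5 | methyl 4-hydroxy-3-{[(2R)-3-hydroxy-1-[methoxy(methyl)amino]-1-oxopropan-2-yl]oxy}benzoate | COC(=O)c1ccc(O)c(O[C@H](CO)C(=O)N(C)OC)c1
F2 | step 5 | [4-(benzyloxy)-3-methoxyphenyl]magnesium bromide | COc1cc([Mg]Br)ccc1OCc1ccccc1
F3 | step 5 | methyl 3-{[(2R)-1-[4-(benzyloxy)-3-methoxyphenyl]-3-hydroxy-1-oxopropan-2-yl]oxy}-4-hydroxybenzoate | COC(=O)c1ccc(O)c(O[C@H](CO)C(=O)c2ccc(OCc3ccccc3)c(OC)c2)c1
F4 | step 5 | methyl 3-{[(2R)-1-[4-(benzyloxy)-3-methoxyphenyl]-1,3-dihydroxypropan-2-yl]oxy}-4-hydroxybenzoate (C1 epimer mixture) | COC(=O)c1ccc(O)c(O[C@H](CO)C(O)c2ccc(OCc3ccccc3)c(OC)c2)c1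
F5 | step 5 | methyl (2R,3R)-2-[4-(benzyloxy)-3-methoxyphenyl]-3-(hydroxymethyl)-2,3-dihydro-1,4-benzodioxine-6-carboxylate | COC(=O)c1ccc2c(c1)O[C@H](CO)[C@@H](c1ccc(OCc3ccccc3)c(OC)c1)O2
F6 | step 10 | (E)-1-[2,4-bis(benzyloxy)-6-hydroxyphenyl]-3-{(2R,3R)-2-[4-(benzyloxy)-3-methoxyphenyl]-3-(hydroxymethyl)-2,3-dihydro-1,4-benzodioxin-6-yl}prop-2-en-1-one | O=C(/C=C/c1ccc2c(c1)O[C@H](CO)[C@@H](c1ccc(OCc3ccccc3)c(OC)c1)O2)c1c(O)cc(OCc2ccccc2)cc1OCc1ccccc1
F7 | step 10 | (2R)-5,7-bis(benzyloxy)-2-{(2R,3R)-2-[4-(benzyloxy)-3-methoxyphenyl]-3-(hydroxymethyl)-2,3-dihydro-1,4-benzodioxin-6-yl}-2,3-dihydro-4H-chromen-4-one | O=C1C[C@H](c2ccc3c(c2)O[C@H](CO)[C@@H](c2ccc(OCc4ccccc4)c(OC)c2)O3)Oc2cc(OCc3ccccc3)cc(OCc3ccccc3)c12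
F8 | step 10 | (2R,4R)-5,7-bis(benzyloxy)-2-{(2R,3R)-2-[4-(benzyloxy)-3-methoxyphenyl]-3-(hydroxymethyl)-2,3-dihydro-1,4-benzodioxin-6-yl}-3,4-dihydro-2H-chromen-4-ol | O[C@@H]1C[C@H](c2ccc3c(c2)O[C@H](CO)[C@@H](c2ccc(OCc4ccccc4)c(OC)c2)O3)Oc2cc(OCc3ccccc3)cc(OCc3ccccc3)c12
F9 | step 2 | methyl 4-(benzyloxy)-3-{[(2R)-3-(benzyloxy)-1-oxopropan-2-yl]oxy}benzoate | COC(=O)c1ccc(OCc2ccccc2)c(O[C@H](COCc2ccccc2)C=O)c1
A1 | direct plan | 5,7-bis(methoxymethoxy)-4H-chromen-4-one | O=c1ccoc2cc(OCOC)cc(OCOC)c12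
A2 | direct plan | (S)-4-benzyl-3-[(2S,3R)-2-(5-bromo-2-iodophenoxy)-3-hydroxy-3-[3-methoxy-4-(methoxymethoxy)phenyl]propanoyl]oxazolidin-2-one | COCOc1ccc([C@@H](O)[C@H](Oc2cc(Br)ccc2I)C(=O)N3[C@@H](Cc4ccccc4)COC3=O)cc1OC
A3 | direct plan | (1R,2R)-2-(5-bromo-2-iodophenoxy)-1-[3-methoxy-4-(methoxymethoxy)phenyl]-3-(trityloxy)propan-1-ol | COCOc1ccc([C@@H](O)[C@H](Oc2cc(Br)ccc2I)COC(c3ccccc3)(c4ccccc4)c5ccccc5)cc1OC
A4 | direct plan | (2R,3R)-6-bromo-2-[3-methoxy-4-(methoxymethoxy)phenyl]-3-[(trityloxy)methyl]-2,3-dihydro-1,4-benzodioxine | COCOc1ccc([C@H]2Oc3ccc(Br)cc3O[C@@H]2COC(c4ccccc4)(c5ccccc5)c6ccccc6)cc1OC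
A5 | direct plan | [(2R,3R)-2-[3-methoxy-4-(methoxymethoxy)phenyl]-3-[(trityloxy)methyl]-2,3-dihydro-1,4-benzodioxin-6-yl]boronic acid | COCOc1ccc([C@H]2Oc3ccc(B(O)O)cc3O[C@@H]2COC(c4ccccc4)(c5ccccc5)c6ccccc6)cc1OC
A6 | direct plan | (2S)-5,7-bis(methoxymethoxy)-2-[(2R,3R)-2-[3-methoxy-4-(methoxymethoxy)phenyl]-3-[(trityloxy)methyl]-2,3-dihydro-1,4-benzodioxin-6-yl]chroman-4-one | COCOc1ccc([C@H]2Oc3ccc([C@@H]4CC(=O)c5c(OCOC)cc(OCOC)cc5O4)cc3O[C@@H]2COC(c6ccccc6)(c7ccccc7)c8ccccc8)cc1OC
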